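**Plan**
- Cuts, in retrosynthetic order: the O–Si bond at C7, then C4–C4a (aryl ketone bond of ring C), then the C2–O1 aryl ether, then the three-carbon chain and the allyl/prenyl C–C bonds on rings A and B.
- Forward: ring A bromophenol 8 is made from 4-bromoresorcinol; ring B with its fused dimethylpyran ring D (carbonate 18) is made from 4-iodophenol.
- The halves are joined at C2–O1, the vinyl group is turned into a Weinreb amide, ring C closes last, and desilylation ends the route.
- Enabling feature: the ketone carbon C4 sits on C4a of ring A, ortho to C8a–O1, so a C4a bromide can become the nucleophile that closes ring C once the C2–O1 bond exists.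
- Stereochemistry: the single stereocentre C2 (S) is set by the chiral ligand in the iridium-catalysed allylic etherification and is only carried along afterwards.

Key step: step 14

Assumption: the iridium catalyst is taken to show its usual sense of induction with cinnamyl carbonates, so the (Sa,S,S)-ligand is specified for the S ether; the mirror-image ligand would be used otherwise, with nothing else changed.

Abbreviations: prenyl = 3-methylbut-2-en-1-yl; TIPS = triisopropylsilyl; ArB = 2,2-dimethyl-8-prenylchroman-6-yl (ring B with fused ring D); ArA = 6-bromo-2-prenyl-3-(TIPS-oxy)phenyl (ring A, bonded through the oxygen on its C1).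

Step 1
Reactants: 1 4-bromoresorcinol
Product: 2 2-bromo-5-(TIPS-oxy)phenol
Conditions: TIPSCl (1.05 equiv), imidazole (2.2 equiv), DMF, 0 °C
Reagents that add atoms: chlorotriisopropylsilane, CC(C)[Si](Cl)(C(C)C)C(C)C
Why: Imidazole-mediated phenol silylation; the hydroxyl para to bromine is unhindered, whereas the one ortho to bromine is shielded and held in an O–H···Br hydrogen bond, so one equivalent of the bulky chlorosilane should go to the remote oxygen.

Step 2
Reactants: 2 2-bromo-5-(TIPS-oxy)phenol; 3 allyl bromide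
Product: 4 2-(allyloxy)-1-bromo-4-(TIPS-oxy)benzene
Conditions: K2CO3 (1.5 equiv), acetone, 56 °C
Reagents that add atoms: allyl bromide (3), C=CCBr
Why: Williamson etherification of the remaining acidic ortho-bromophenol with a reactive allylic halide, under conditions that an aryl TIPS ether should tolerate.

Step 3
Reactants: 4 2-(allyloxy)-1-bromo-4-(TIPS-oxy)benzene
Product: 6 2-allyl-6-bromo-3-(TIPS-oxy)phenol, via ortho-dienone 5 (not isolated)
Conditions: N,N-diethylaniline, 190 °C, argon
Reagents that add atoms: none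
Why: Aromatic Claisen rearrangement; the only ortho carbon bearing hydrogen is the one between the two oxygens, so the [3,3] shift should place the allyl group there and dienone 5 then tautomerises to the phenol.

Step 4
Reactants: 6 2-allyl-6-bromo-3-(TIPS-oxy)phenol; 7 2-methyl-2-butene
Product: 8 6-bromo-2-prenyl-3-(TIPS-oxy)phenol
Conditions: 2-methyl-2-butene (excess), second-generation Grubbs catalyst RuCl2(=CHPh)(H2IMes)(PCy3) (3 mol%), CH2Cl2, 40 °C
Reagents that add atoms: 2-methyl-2-butene (7), CC=C(C)C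
Why: Olefin cross-metathesis of a terminal allyl arene with excess 2-methyl-2-butene, a standard allyl-to-prenyl conversion compatible with free phenols, aryl bromides and silyl ethers.

Step 5
Reactants: 9 4-iodophenol; 10 prenyl bromide
Product: 12 4-iodo-2,6-diprenylphenol, via 4-iodo-2-prenylphenol 11 (not isolated)
Conditions: NaH (1.1 equiv), toluene, rt, then prenyl bromide (1.1 equiv); second charge of NaH and prenyl bromide (1.1 equiv each), rt
Reagents that add atoms: prenyl bromide (10), CC(C)=CCBr
Why: C-Alkylation of a sodium phenoxide in a non-polar solvent, where the tight ion pair directs the allylic halide to the ortho carbons; with the para position blocked by iodine both ortho positions should be prenylated in turn, as known for para-halophenols.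

Step 6
Reactants: 12 4-iodo-2,6-diprenylphenol
Product: 13 6-iodo-2,2-dimethyl-8-prenylchroman
Conditions: p-TsOH·H2O (10 mol%), toluene, 60 °C
Reagents that add atoms: none
Why: Brønsted acid-catalysed intramolecular hydroalkoxylation (Markovnikov protonation to the tertiary cation and capture by the phenol oxygen) closes ring D; the molecule has only one hydroxyl, so the second prenyl group has no partner and should survive catalytic acid.

Step 7
Reactants: 13 6-iodo-2,2-dimethyl-8-prenylchroman; 14 methyl acrylate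
Product: 15 methyl (2E)-3-ArB-prop-2-enoate
Conditions: methyl acrylate (1.5 equiv), Pd(OAc)2 (5 mol%), P(o-tol)3 (10 mol%), Et3N (2 equiv), DMF, 90 °C
Reagents that add atoms: methyl acrylate (14), C=CC(=O)OC
Why: Mizoroki–Heck reaction of an aryl iodide with an acrylate; syn insertion and syn β-hydride elimination should give the E-cinnamate, and the remote trisubstituted prenyl alkene does not insert.

Step 8
Reactants: 15 methyl (2E)-3-ArB-prop-2-enoate
Product: 17 (2E)-3-ArB-prop-2-en-1-ol, via enal 16 (not isolated)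
Conditions: i-Bu2AlH (2.5 equiv), CH2Cl2, −78 °C; aqueous Rochelle salt
Reagents that add atoms: none
Why: 1,2-Reduction of an α,β-unsaturated ester by i-Bu2AlH at low temperature through enal 16 to the allylic alcohol, leaving isolated alkenes untouched.

Step 9
Reactants: 17 (2E)-3-ArB-prop-2-en-1-ol
Product: 18 (2E)-3-ArB-prop-2-en-1-yl methyl carbonate
Conditions: ClCO2Me (1.5 equiv), pyridine (2 equiv), CH2Cl2, 0 °C
Reagents that add atoms: methyl chloroformate, COC(=O)Cl
Why: Acylation of a primary allylic alcohol by a chloroformate with pyridine as base and nucleophilic catalyst.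

Step 10
Reactants: 8 6-bromo-2-prenyl-3-(TIPS-oxy)phenol; 18 (2E)-3-ArB-prop-2-en-1-yl methyl carbonate
Product: 20 (S)-branched allyl aryl ether ArA–O–CH(ArB)–CH=CH2, via lithium aryloxide 19 (not isolated)
Conditions: 8 (1.5 equiv), LiN(SiMe3)2 (1.5 equiv), THF, 0 °C; then 18, [Ir(cod)Cl]2 (2 mol%), (Sa,S,S)-O,O′-(1,1′-binaphthyl-2,2′-diyl)-N,N-bis(1-phenylethyl)phosphoramidite (4 mol%), THF, 50 °C
Reagents that add atoms: none
Why: Iridium-catalysed asymmetric allylic etherification: the cyclometalated iridium–phosphoramidite complex ionises the linear carbonate and the aryloxide attacks the aryl-substituted allyl terminus, so the branched ether should form with C2 set as S by the chiral ligand (catalyst control).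

Step 11
Reactants: 20 (S)-branched allyl aryl ether ArA–O–CH(ArB)–CH=CH2
Product: 22 (3S)-3-ArB-3-(ArA-oxy)propan-1-ol, via B-alkyl-9-BBN 21 (not isolated)
Conditions: 9-BBN (1.5 equiv), THF, 0 °C to rt; then NaBO3·4H2O (5 equiv), THF/H2O, rt
Reagents that add atoms: sodium perborate (NaBO3·4H2O, oxygen source), [Na+].[Na+].O[B-]1(O)OO[B-](O)(O)OO1
Why: Hydroboration–oxidation; 9-BBN adds anti-Markovnikov to the monosubstituted vinyl group far faster than to the two trisubstituted prenyl alkenes, and the mild perborate oxidation should spare the aryl silyl ether and the stereocentre.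

Step 12
Reactants: 22 (3S)-3-ArB-3-(ArA-oxy)propan-1-ol
Product: 24 (3S)-3-ArB-3-(ArA-oxy)propanoic acid, via aldehyde 23 (not isolated)
Conditions: TEMPO (0.2 equiv), PhI(OAc)2 (2.5 equiv), MeCN/CH2Cl2/H2O, rt
Reagents that add atoms: water, O
Why: Oxoammonium (TEMPO/PhI(OAc)2) oxidation of a primary alcohol through aldehyde 23 and its hydrate to the acid, under non-basic conditions that should not trigger β-elimination of the aryloxide.

Step 13
Reactants: 24 (3S)-3-ArB-3-(ArA-oxy)propanoic acid
Product: 26 (3S)-N-methoxy-N-methyl-3-ArB-3-(ArA-oxy)propanamide, via acyl imidazole 25 (not isolated)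
Conditions: CDI (1.2 equiv), CH2Cl2, rt; then MeNH(OMe)·HCl (1.5 equiv), rt
Reagents that add atoms: N,O-dimethylhydroxylamine hydrochloride, CNOC.Cl
Why: Weinreb amide formation through the acyl imidazole (CDI activation), which needs no added base and so should not cause E1cB loss of the β-aryloxy group.

Step 14
Reactants: 26 (3S)-N-methoxy-N-methyl-3-ArB-3-(ArA-oxy)propanamide
Product: 29 (2S)-2-ArB-8-prenyl-7-(TIPS-oxy)chroman-4-one, via aryllithium 27 (not isolated), via lithium hemiaminal alkoxide 28 (not isolated)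
Conditions: t-BuLi (2.1 equiv), THF, −78 °C; then AcOH (3 equiv) in THF, −78 °C to rt
Reagents that add atoms: none
Why: Bromine–lithium exchange at C4a is much faster at −78 °C than addition of t-BuLi to the amide, and the second equivalent destroys the t-BuBr formed; aryllithium 27 then attacks the carbonyl of the tethered Weinreb amide and forms the C4–C4a bond. This is a Parham cyclisation, the intramolecular form of aryllithium acylation by an N-methoxy-N-methylamide, known for chroman-4-ones. Ring C closes in a 6-exo-trig mode, the amide C=O lying outside the new six-membered ring. No stereocentre is created in 29 (the carbinol carbon of 28 collapses to the ketone), and C2, set in step 10, is not involved. The step needs exchange to beat amide attack and ring closure to beat proton transfer from C3–H or C2–H to the aryllithium; the oxygen-flanked bromide, the six-membered geometry and the low temperature should secure this, and the position of bromine fixes closure at C4a. The five-membered lithium chelate 28 should persist until the acetic acid quench at −78 °C, so the ketone never meets base and can neither lose the aryloxide by β-elimination nor add a second organolithium; the silyl ether is para to lithium and cannot migrate, and the prenyl groups are inert.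

Step 15
Reactants: 29 (2S)-2-ArB-8-prenyl-7-(TIPS-oxy)chroman-4-one
Product: 30 (2S)-2-ArB-7-hydroxy-8-prenylchroman-4-one (target)
Conditions: Bu4NF (1.2 equiv), AcOH (1.5 equiv), THF, 0 °C
Reagents that add atoms: none
Why: Fluoride cleavage of an aryl silyl ether, buffered with acetic acid so that the flavanone should not open to the chalcone and C2 keeps its configuration.

**Compound list**
1 | 4-bromoresorcinol (4-bromobenzene-1,3-diol) | Oc1ccc(Br)c(O)c1 | starting material
2 | 2-bromo-5-(TIPS-oxy)phenol | Oc1cc(O[Si](C(C)C)(C(C)C)C(C)C)ccc1Br | intermediate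
3 | allyl bromide | C=CCBr | starting material
4 | 2-(allyloxy)-1-bromo-4-(TIPS-oxy)benzene | C=CCOc1cc(O[Si](C(C)C)(C(C)C)C(C)C)ccc1Br | intermediate
5 | 6-allyl-2-bromo-5-(TIPS-oxy)cyclohexa-2,4-dien-1-one (ortho-dienone, racemic) | O=C1C(Br)=CC=C(O[Si](C(C)C)(C(C)C)C(C)C)C1CC=C | intermediate (not isolated)
6 | 2-allyl-6-bromo-3-(TIPS-oxy)phenol | C=CCc1c(O)c(Br)ccc1O[Si](C(C)C)(C(C)C)C(C)C | intermediate
7 | 2-methyl-2-butene | CC=C(C)C | starting material
8 | 6-bromo-2-prenyl-3-(TIPS-oxy)phenol | CC(C)=CCc1c(O)c(Br)ccc1O[Si](C(C)C)(C(C)C)C(C)C | intermediate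
9 | 4-iodophenol | Oc1ccc(I)cc1 | starting material
10 | prenyl bromide (1-bromo-3-methylbut-2-ene) | CC(C)=CCBr | starting material
11 | 4-iodo-2-prenylphenol | CC(C)=CCc1cc(I)ccc1O | intermediate (not isolated)
12 | 4-iodo-2,6-diprenylphenol | CC(C)=CCc1cc(I)cc(CC=C(C)C)c1O | intermediate
13 | 6-iodo-2,2-dimethyl-8-prenylchroman | CC(C)=CCc1cc(I)cc2c1OC(C)(C)CC2 | intermediate
14 | methyl acrylate | C=CC(=O)OC | starting material
15 | methyl (2E)-3-(2,2-dimethyl-8-prenylchroman-6-yl)prop-2-enoate | COC(=O)/C=C/c1cc(CC=C(C)C)c2OC(C)(C)CCc2c1 | intermediate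
16 | (2E)-3-(2,2-dimethyl-8-prenylchroman-6-yl)prop-2-enal | O=C/C=C/c1cc(CC=C(C)C)c2OC(C)(C)CCc2c1 | intermediate (not isolated)
17 | (2E)-3-(2,2-dimethyl-8-prenylchroman-6-yl)prop-2-en-1-ol | OC/C=C/c1cc(CC=C(C)C)c2OC(C)(C)CCc2c1 | intermediate
18 | (2E)-3-(2,2-dimethyl-8-prenylchroman-6-yl)prop-2-en-1-yl methyl carbonate | COC(=O)OC/C=C/c1cc(CC=C(C)C)c2OC(C)(C)CCc2c1 | intermediate
19 | lithium 6-bromo-2-prenyl-3-(TIPS-oxy)phenoxide | [Li]Oc1c(Br)ccc(O[Si](C(C)C)(C(C)C)C(C)C)c1CC=C(C)C | intermediate (not isolated)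
20 | 1-bromo-2-{[(1S)-1-(2,2-dimethyl-8-prenylchroman-6-yl)prop-2-en-1-yl]oxy}-3-prenyl-4-(TIPS-oxy)benzene | C=C[C@@H](c1cc(CC=C(C)C)c2OC(C)(C)CCc2c1)Oc1c(Br)ccc(O[Si](C(C)C)(C(C)C)C(C)C)c1CC=C(C)C | intermediate
21 | B-[(3S)-3-ArB-3-(ArA-oxy)propyl]-9-borabicyclo[3.3.1]nonane | C1CC2CCCC(C1)B2CC[C@@H](c1cc(CC=C(C)C)c2OC(C)(C)CCc2c1)Oc1c(Br)ccc(O[Si](C(C)C)(C(C)C)C(C)C)c1CC=C(C)C | intermediate (not isolated)
22 | (3S)-3-ArB-3-(ArA-oxy)propan-1-ol | OCC[C@@H](c1cc(CC=C(C)C)c2OC(C)(C)CCc2c1)Oc1c(Br)ccc(O[Si](C(C)C)(C(C)C)C(C)C)c1CC=C(C)C | intermediate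
23 | (3S)-3-ArB-3-(ArA-oxy)propanal | O=CC[C@@H](c1cc(CC=C(C)C)c2OC(C)(C)CCc2c1)Oc1c(Br)ccc(O[Si](C(C)C)(C(C)C)C(C)C)c1CC=C(C)C | intermediate (not isolated)
24 | (3S)-3-ArB-3-(ArA-oxy)propanoic acid | OC(=O)C[C@@H](c1cc(CC=C(C)C)c2OC(C)(C)CCc2c1)Oc1c(Br)ccc(O[Si](C(C)C)(C(C)C)C(C)C)c1CC=C(C)C | intermediate
25 | (3S)-3-ArB-3-(ArA-oxy)-1-(imidazol-1-yl)propan-1-one | O=C(C[C@@H](c1cc(CC=C(C)C)c2OC(C)(C)CCc2c1)Oc1c(Br)ccc(O[Si](C(C)C)(C(C)C)C(C)C)c1CC=C(C)C)n1ccnc1 | intermediate (not isolated)
26 | (3S)-N-methoxy-N-methyl-3-ArB-3-(ArA-oxy)propanamide | CON(C)C(=O)C[C@@H](c1cc(CC=C(C)C)c2OC(C)(C)CCc2c1)Oc1c(Br)ccc(O[Si](C(C)C)(C(C)C)C(C)C)c1CC=C(C)C | intermediate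
27 | aryllithium from 26 (lithium in place of bromine, S) | CON(C)C(=O)C[C@@H](c1cc(CC=C(C)C)c2OC(C)(C)CCc2c1)Oc1c([Li])ccc(O[Si](C(C)C)(C(C)C)C(C)C)c1CC=C(C)C | intermediate (not isolated)
28 | lithium (2S)-4-[methoxy(methyl)amino]-2-ArB-8-prenyl-7-(TIPS-oxy)chroman-4-olate (C4 configuration undefined) | CON(C)C1(O[Li])C[C@@H](c2cc(CC=C(C)C)c3OC(C)(C)CCc3c2)Oc2c1ccc(O[Si](C(C)C)(C(C)C)C(C)C)c2CC=C(C)C | intermediate (not isolated)
29 | (2S)-2-ArB-8-prenyl-7-(TIPS-oxy)chroman-4-one | O=C1C[C@@H](c2cc(CC=C(C)C)c3OC(C)(C)CCc3c2)Oc2c1ccc(O[Si](C(C)C)(C(C)C)C(C)C)c2CC=C(C)C | intermediate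
30 | (2S)-2-(2,2-dimethyl-8-prenylchroman-6-yl)-7-hydroxy-8-prenylchroman-4-one | CC(C)=CCc1cc([C@@H]2CC(=O)c3ccc(O)c(CC=C(C)C)c3O2)cc2c1OC(C)(C)CC2 | target

**Totals**
Total step count: 15.
Longest linear sequence: 11 steps (9 → 12 → 13 → 15 → 17 → 18 → 20 → 22 → 24 → 26 → 29 → 30; steps 5–15).

**Steps most likely to fail**

1. Step 10. The doubly ortho-substituted aryloxide may attack the allyliridium intermediate too slowly, so that linear ether forms or the branched product re-ionises and loses enantiopurity. The fallback sets out from 15 and returns at 26, bypassing steps 8–13, and makes the C2–O1 bond by SN2 displacement instead of allyl-metal chemistry. Copper-catalysed asymmetric conjugate borylation of 15 (CuCl, NaOt-Bu, a Josiphos-type ferrocenyl bisphosphine of the antipode that gives the R product, B2pin2, MeOH, THF, rt) should give methyl (3R)-3-ArB-3-(pinacolboryl)propanoate F1. This is oxidised in the same flask with NaBO3·4H2O, with retention, to methyl (3R)-3-ArB-3-hydroxypropanoate F2. Mitsunobu etherification of F2 with phenol 8 (PPh3, DIAD, toluene, 0 °C) should proceed with inversion to methyl (3S)-3-ArB-3-(ArA-oxy)propanoate F3; some erosion of enantiopurity at this electron-rich benzylic centre would have to be checked. Aminolysis of F3 with Me2AlN(OMe)Me (from AlMe3 and MeNH(OMe)·HCl, CH2Cl2, 0 °C to rt) then gives 26.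

2. Step 14. Proton transfer to the aryllithium from C3–H, followed by β-elimination of the aryloxide, or direct addition of t-BuLi to the amide may compete with ring closure. The fallback sets out from 24 and returns at 29, using the carboxylate form of the Parham cyclisation, whose electrophile is inert to t-BuLi and hardly enolisable. Acid 24 is deprotonated with MeLi (1.0 equiv, THF, −100 °C) to lithium (3S)-3-ArB-3-(ArA-oxy)propanoate F4. t-BuLi (2.1 equiv, −100 to −78 °C) should give the C4a-lithiated lithium carboxylate F5, which closes to the cyclic dilithium chroman-4,4-diolate F6. The acetic acid quench at −78 °C releases 29.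

3. Step 5. O-Alkylation and incomplete second C-alkylation of the phenoxide may give mixtures that are hard to separate. The fallback sets out from 9 and returns at 12, placing both ortho carbon chains by sigmatropic rearrangement instead of phenoxide C-alkylation. O-Allylation of 9 (allyl bromide 3, K2CO3, acetone) gives 1-(allyloxy)-4-iodobenzene F7, and Claisen rearrangement (N,N-diethylaniline, 190 °C) gives 2-allyl-4-iodophenol F8. A second O-allylation gives 2-allyl-1-(allyloxy)-4-iodobenzene F9, and a second Claisen rearrangement gives 2,6-diallyl-4-iodophenol F10. Double cross-metathesis of F10 with 2-methyl-2-butene 7 (second-generation Grubbs catalyst RuCl2(=CHPh)(H2IMes)(PCy3), CH2Cl2, 40 °C) then gives 12.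

**Further compounds**
F1 | step 10 | methyl (3R)-3-ArB-3-(4,4,5,5-tetramethyl-1,3,2-dioxaborolan-2-yl)propanoate | COC(=O)C[C@@H](B1OC(C)(C)C(C)(C)O1)c1cc(CC=C(C)C)c2OC(C)(C)CCc2c1
F2 | step 10 | methyl (3R)-3-ArB-3-hydroxypropanoate | COC(=O)C[C@@H](O)c1cc(CC=C(C)C)c2OC(C)(C)CCc2c1
F3 | step 10 | methyl (3S)-3-ArB-3-(ArA-oxy)propanoate | COC(=O)C[C@@H](c1cc(CC=C(C)C)c2OC(C)(C)CCc2c1)Oc1c(Br)ccc(O[Si](C(C)C)(C(C)C)C(C)C)c1CC=C(C)C
F4 | step 14 | lithium (3S)-3-ArB-3-(ArA-oxy)propanoate | [Li]OC(=O)C[C@@H](c1cc(CC=C(C)C)c2OC(C)(C)CCc2c1)Oc1c(Br)ccc(O[Si](C(C)C)(C(C)C)C(C)C)c1CC=C(C)C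
F5 | step 14 | C4a-lithiated lithium carboxylate from F4 (lithium in place of bromine, S) | [Li]OC(=O)C[C@@H](c1cc(CC=C(C)C)c2OC(C)(C)CCc2c1)Oc1c([Li])ccc(O[Si](C(C)C)(C(C)C)C(C)C)c1CC=C(C)C
F6 | step 14 | dilithium (2S)-2-ArB-8-prenyl-7-(TIPS-oxy)chroman-4,4-diolate | [Li]OC1(O[Li])C[C@@H](c2cc(CC=C(C)C)c3OC(C)(C)CCc3c2)Oc2c1ccc(O[Si](C(C)C)(C(C)C)C(C)C)c2CC=C(C)C
F7 | step 5 | 1-(allyloxy)-4-iodobenzene | C=CCOc1ccc(I)cc1
F8 | step 5 | 2-allyl-4-iodophenol | C=CCc1cc(I)ccc1O
F9 | step 5 | 2-allyl-1-(allyloxy)-4-iodobenzene | C=CCOc1ccc(I)cc1CC=C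
F10 | step 5 | 2,6-diallyl-4-iodophenol | C=CCc1cc(I)cc(CC=C)c1O
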